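**Plan**

1. Cuts: C12–C13 (sp3–sp2 Suzuki–Miyaura coupling) removes the hydroxy-butenolide side chain. The C4 ester/C6 hydroxyl pair is traced to an 18,6α-lactone and from there to a C4 ketone. Ring B is then cut at C5–C6 and C8–C9 in one stroke.
2. Enabling feature: in ring B the 1,3-diol unit C6(OH)–C7H2–C8(OH)CH3 is a latent 3-oxobutanal. Its two carbinol carbons are bonded to C5 and C9, which both sit on the quaternary C10. A ring A fragment nucleophilic at C5 (silyl enol ether of the C4 ketone) and at C9 (γ-carbon of an allylboronate C9=C11–C12–B) can therefore be annulated (3+3) with a 3-oxobutanal acetal.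
3. Forward order: ring A with C10 (step 1), allylboronate (step 2), (3+3) annulation closing ring B (step 4), C4 ketone to enol triflate, carbonylative lactonisation and reductive methylation for C4/C18 (steps 6–8), lactone opening (step 9), side chain joined at C12–C13 (step 17).
4. Stereochemistry: C10 from the chiral copper catalyst; C6 from the (S,S)-pentane-2,4-diol acetal template; C8 and C9 from the closed chair allylboration transition state; C5 by equilibration to the trans ring fusion; C4 from the lactone tether; C15/C16 from a catalytic asymmetric vinylogous Mukaiyama aldol reaction; C13=C14 from an (E)-vinyl iodide.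
5. Atom labels are labdane-type: ring A = C1–C5 and C10, ring B = C5–C10, C11/C12 on C9, C18 = ester carbon on C4, C13–C16 = side chain up to the butenolide carbon.

Key step: step 4

Remark: the SMILES is read as (4R,5R,6S,8R,9R,10S,13E,15S,16S), that is 5α-H, 6α-OH, 8α-OH, 9β side chain, 10β-CH3 and an α (equatorial) ester on C4; the route is drawn for this isomer.

Step 1
Reactants: 1 3-methylcyclohex-2-en-1-one
Product: 3 triethyl{[(3R)-3-ethenyl-3-methylcyclohex-1-en-1-yl]oxy}silane, via aluminium enolate 2 (not isolated)
Conditions: CH2=CHMgBr, Me2AlCl, Et2O, −30 °C; CuTC (monovalent copper thiophene-2-carboxylate, 5 mol %), chiral SimplePhos-type amidophosphine ligand (10 mol %, enantiomer chosen for the future 10S centre), −30 °C; then Et3SiOTf, −30 → 0 °C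
Reagents that add atoms: vinylmagnesium bromide, C=C[Mg]Br; triethylsilyl trifluoromethanesulfonate, CC[Si](CC)(CC)OS(=O)(=O)C(F)(F)F
Why: Copper-catalysed asymmetric conjugate addition of an alkenylaluminium reagent to a 3-substituted cyclohexenone should create the C10 quaternary centre with the face set by the chiral ligand, and O-silylation of the aluminium enolate fixes the enol double bond regiospecifically between C4 and C5, the position that kinetic deprotonation of the ketone would not give.

Step 2
Reactants: 3 triethyl{[(3R)-3-ethenyl-3-methylcyclohex-1-en-1-yl]oxy}silane; 4 2-allyl-4,4,5,5-tetramethyl-1,3,2-dioxaborolane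
Product: 5 triethyl({(3R)-3-methyl-3-[(1E)-3-(4,4,5,5-tetramethyl-1,3,2-dioxaborolan-2-yl)prop-1-en-1-yl]cyclohex-1-en-1-yl}oxy)silane
Conditions: 4 (3 equiv), second-generation Hoveyda–Grubbs catalyst (5 mol %), CH2Cl2, 40 °C
Reagents that add atoms: none
Why: Olefin cross-metathesis, in which the vinyl group on the quaternary carbon cannot homodimerise and the trisubstituted silyl enol ether is a spectator, so exchange with the allylboronate should give the 1,2-disubstituted allylic boronate, the bulky C10 substituent favouring the (E) isomer.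

Step 3
Reactants: 6 4,4-dimethoxybutan-2-one; 7 (2S,4S)-pentane-2,4-diol
Product: 8 1-[(4S,6S)-4,6-dimethyl-1,3-dioxan-2-yl]propan-2-one
Conditions: pyridinium p-toluenesulfonate (cat.), benzene, 60 °C, methanol distilled off
Reagents that add atoms: none
Why: Acid-catalysed transacetalisation driven by removal of methanol; the diol is C2-symmetric, so the acetal carbon is not a stereocentre and a single compound should result.

Step 4
Reactants: 5 allylboronate silyl enol ether; 8 chiral keto acetal
Product: 10 8α-hydroxy-6α-{[(2S,4S)-4-hydroxypentan-2-yl]oxy}-8β,10β-dimethyl-9β-vinyl-5α-decalin-4-one, via open-chain keto ether boronate 9 (not isolated)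
Conditions: TiCl4 (1.1 equiv), CH2Cl2, −78 °C; then −78 → −20 °C; aq. NaHCO3
Reagents that add atoms: none
Why: TiCl4 ionises the dioxane of 8 at the C–O bond next to its axial methyl group while the enol ether carbon C5 of 5 attacks the acetal carbon C6 from the rear (a chiral-acetal Mukaiyama aldol reaction, SN2-like with inversion), and the C8 ketone thus tethered to ring A is then allylated at C9 by the (E)-allylboronate through a closed six-membered B–O transition state (Lewis-acid-accelerated intramolecular allylboration), so that C5–C6 and C8–C9 are both formed in one flask. The closest known reaction types are the pentane-2,4-diol acetal aldol reaction of silyl enol ethers and the intramolecular allylboration of ketones; ring B closes in the 6-exo-trig mode (C9 onto the C8 carbonyl). C6 is set by the (S,S)-template, whose ether oxygen then sits equatorial and anchors the chair of the forming ring B. C8 and C9 are set by the chair–chair transition state in which the (E)-boronate places C10 and the ketone places C7 equatorial on the boron-containing ring, the C8 methyl being axial: O8 and the new vinyl group end up trans-diequatorial (8α-OH, 8β-CH3, 9β-vinyl). C5 should be attacked mainly anti to the allylboronate chain (H5 α), and either C5 epimer closes through the same ring B chair and is equilibrated in step 5. The step needs acetal-before-ketone chemoselectivity and a closed allyl transfer: the first is secured because only the ionised acetal is electrophilic enough for the silyl enol ether, which is far more nucleophilic than the allylboronate, the second because boron transfers the allyl group only to a carbonyl oxygen that is bound to it.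

Step 5
Reactants: 10 ring B adduct carrying the auxiliary
Product: 12 6α,8α-dihydroxy-8β,10β-dimethyl-9β-vinyl-5α-decalin-4-one, via auxiliary ketone 11 (not isolated)
Conditions: Dess–Martin periodinane, NaHCO3, CH2Cl2, 0 °C → rt; then K2CO3, MeOH, rt
Reagents that add atoms: none
Why: Dess–Martin oxidation turns the auxiliary alcohol into a methyl ketone, whose β-alkoxy group (O6) is then expelled by carbonate-induced E1cB elimination (retro-oxa-Michael), while the same base should equilibrate C5 through the C4 enolate to the trans-fused ketone, in which the equatorial 6α-hydroxyl is hydrogen-bonded to the C4 carbonyl.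

Step 6
Reactants: 12 dihydroxy ketone
Product: 15 6α,8α-dihydroxy-8β,10β-dimethyl-9β-vinyl-5α-decal-3-en-4-yl trifluoromethanesulfonate, via bis(trimethylsilyl) ether 13 (not isolated), via silylated enol triflate 14 (not isolated)
Conditions: N-(trimethylsilyl)imidazole, CH2Cl2, rt, evaporate; KN(SiMe3)2, THF, −78 °C; Comins' reagent, −78 °C; 1 M HCl, MeOH, 0 °C
Reagents that add atoms: Comins' reagent [N-(5-chloropyridin-2-yl)bis(trifluoromethanesulfonimide)], O=S(=O)(N(c1ccc(Cl)cn1)S(=O)(=O)C(F)(F)F)C(F)(F)F
Why: After transient silylation of both hydroxyls, KN(SiMe3)2 should remove the kinetically most accessible proton at the C3 methylene (C5–H is a hindered ring-fusion methine), O-sulfonylation of this enolate gives the C3=C4 enol triflate, and methanolic acid then removes the silyl ethers.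

Step 7
Reactants: 15 hydroxy enol triflate
Product: 16 8α-hydroxy-8β,10β-dimethyl-9β-vinyl-5α-decal-3-ene-4-carboxylic acid 18,6α-lactone
Conditions: Pd(PPh3)4 (10 mol %), CO (1 atm), n-Bu3N, LiCl, MeCN, 65 °C
Reagents that add atoms: carbon monoxide, [C-]#[O+]
Why: Palladium-catalysed carbonylative lactonisation of a hydroxy enol triflate, in which oxidative addition, CO insertion and capture of the acylpalladium by the 6α-hydroxyl (peri to the in-plane position on C4) should close the five-membered 18,6α-lactone.

Step 8
Reactants: 16 unsaturated lactone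
Product: 18 8α-hydroxy-4β,8β,10β-trimethyl-9β-vinyl-5α-decalin-4α-carboxylic acid 18,6α-lactone, via lithium lactone enolate 17 (not isolated)
Conditions: LiBH(s-Bu)3 (2.2 equiv), THF, −78 °C; MeI, HMPA, −78 → 0 °C
Reagents that add atoms: iodomethane, CI
Why: Conjugate reduction by the hindered borohydride gives the lactone enolate regiospecifically, and C-methylation should occur on the β face because the tether to the equatorial O6 can hold C18 only in the α (equatorial, peri) position, which sets C4 with the carboxyl carbon α and the methyl β, the opposite of what a free ester enolate would give.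

Step 9
Reactants: 18 saturated lactone
Product: 20 methyl 6α,8α-dihydroxy-4β,8β,10β-trimethyl-9β-vinyl-5α-decalin-4α-carboxylate, via potassium carboxylate 19 (not isolated)
Conditions: KOH, MeOH/H2O, 60 °C; evaporate; MeI, DMF, rt
Reagents that add atoms: potassium hydroxide, [K+].[OH-]; iodomethane, CI
Why: Saponification of the strained trans-fused γ-lactone followed by SN2 O-alkylation of the carboxylate salt with iodomethane should deliver the hydroxy methyl ester without an acidic stage in which the hydroxy acid could relactonise.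

Step 10
Reactants: 20 dihydroxy methyl ester
Product: 21 methyl 8α-hydroxy-4β,8β,10β-trimethyl-6α-(triethylsilyloxy)-9β-vinyl-5α-decalin-4α-carboxylate
Conditions: Et3SiCl, imidazole, DMF, rt
Reagents that add atoms: chlorotriethylsilane, CC[Si](Cl)(CC)CC
Why: Silylation with the chlorosilane and imidazole is selective for the secondary 6-hydroxyl over the tertiary 8-hydroxyl and blocks relactonisation onto the ester during the basic coupling.

Step 11
Reactants: 22 but-2-ynoic acid
Product: 23 (2E)-3-iodobut-2-enoic acid
Conditions: 57% aq. HI, 110 °C (sealed tube)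
Reagents that add atoms: hydrogen iodide, I
Why: Hydroiodination of the ynoic acid followed by acid-mediated equilibration at 110 °C should give the thermodynamically favoured (E)-β-iodo acid, with iodine trans to the carboxyl group.

Step 12
Reactants: 23 (2E)-3-iodobut-2-enoic acid
Product: 24 (2E)-3-iodobut-2-en-1-ol
Conditions: BH3·THF, THF, 0 °C → rt
Reagents that add atoms: none
Why: Borane reduces the carboxylic acid chemoselectively and much faster than it hydroborates the electron-poor trisubstituted iodoalkene, so the alkene geometry is untouched.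

Step 13
Reactants: 24 (2E)-3-iodobut-2-en-1-ol
Product: 25 (2E)-3-iodobut-2-enal
Conditions: MnO2, CH2Cl2, rt
Reagents that add atoms: none
Why: Manganese dioxide oxidises the allylic alcohol to the enal without isomerising the iodoalkene.

Step 14
Reactants: 26 4-methylfuran-2(5H)-one
Product: 27 trimethyl[(4-methylfuran-2-yl)oxy]silane
Conditions: Me3SiOTf, Et3N, CH2Cl2, 0 °C
Reagents that add atoms: trimethylsilyl trifluoromethanesulfonate, C[Si](C)(C)OS(=O)(=O)C(F)(F)F
Why: Soft enolisation of the butenolide with the silyl triflate and amine gives the aromatic 2-silyloxyfuran, the dienolate equivalent needed for a γ-selective aldol reaction.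

Step 15
Reactants: 25 (2E)-3-iodobut-2-enal; 27 2-silyloxyfuran
Product: 28 (5S)-5-[(1S,2E)-1-hydroxy-3-iodobut-2-en-1-yl]-4-methylfuran-2(5H)-one
Conditions: Ti(OiPr)4 (20 mol %), BINOL (20 mol %, enantiomer chosen for the 15S,16S adduct), Et2O, −20 °C; 1 M HCl
Reagents that add atoms: none
Why: Catalytic asymmetric vinylogous Mukaiyama aldol reaction, in which the silyloxyfuran reacts at its γ carbon (C16), Lewis-acid-promoted additions of this class favour the threo (like) relationship of the two new stereocentres, and the BINOL–titanium catalyst should select the aldehyde face to give (15S,16S).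

Step 16
Reactants: 28 hydroxy vinyl iodide butenolide
Product: 29 (5S)-5-[(1S,2E)-3-iodo-1-(triethylsilyloxy)but-2-en-1-yl]-4-methylfuran-2(5H)-one
Conditions: Et3SiCl, imidazole, CH2Cl2, 0 °C
Reagents that add atoms: chlorotriethylsilane, CC[Si](Cl)(CC)CC
Why: Silylation of the allylic alcohol prevents base-induced retro-vinylogous-aldol cleavage of the hydroxyalkyl butenolide during the cross-coupling.

Step 17
Reactants: 21 silyl-protected vinyl decalin ester; 29 silyl-protected vinyl iodide
Product: 31 6,15-bis-O-triethylsilyl ether of the target, via B-alkyl-9-BBN 30 (not isolated)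
Conditions: 9-BBN, THF, rt → 50 °C; then 29, Pd(dppf)Cl2 (5 mol %), AsPh3, K3PO4 (aq.), DMF, rt
Reagents that add atoms: none
Why: 9-BBN adds to the terminal vinyl group at C12 (anti-Markovnikov), and the B-alkyl borane then undergoes Suzuki–Miyaura coupling with the vinyl iodide with retention of the (E) geometry, forming the C12–C13 bond under conditions mild enough for the butenolide.

Step 18
Reactants: 31 bis-silyl ether
Product: 32 methyl (1R,4aS,5R,6R,8S,8aR)-6,8-dihydroxy-5-[(3E,5S)-5-hydroxy-3-methyl-5-[(2S)-3-methyl-5-oxo-2,5-dihydrofuran-2-yl]pent-3-en-1-yl]-1,4a,6-trimethyldecahydronaphthalene-1-carboxylate (CNP0104474.1)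
Conditions: HF·pyridine, pyridine, THF, 0 °C → rt
Reagents that add atoms: none
Why: Fluoride cleaves both silicon–oxygen bonds under buffered conditions that should spare the butenolide, the allylic alcohol and the γ-hydroxy ester.

**Compound list**

1 | 3-methylcyclohex-2-en-1-one | CC1=CC(=O)CCC1 | starting material
2 | dimethylaluminium (3R)-3-ethenyl-3-methylcyclohex-1-en-1-olate | C1CCC(O[Al](C)C)=C[C@@]1(C)C=C | intermediate
3 | triethyl{[(3R)-3-ethenyl-3-methylcyclohex-1-en-1-yl]oxy}silane | C1CCC(O[Si](CC)(CC)CC)=C[C@@]1(C)C=C | intermediate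
4 | 2-allyl-4,4,5,5-tetramethyl-1,3,2-dioxaborolane | C=CCB1OC(C)(C)C(C)(C)O1 | starting material
5 | triethyl({(3R)-3-methyl-3-[(1E)-3-(4,4,5,5-tetramethyl-1,3,2-dioxaborolan-2-yl)prop-1-en-1-yl]cyclohex-1-en-1-yl}oxy)silane | C1CCC(O[Si](CC)(CC)CC)=C[C@@]1(C)/C=C/CB2OC(C)(C)C(C)(C)O2 | intermediate
6 | 4,4-dimethoxybutan-2-one | CC(=O)CC(OC)OC | starting material
7 | (2S,4S)-pentane-2,4-diol | C[C@H](O)C[C@H](C)O | starting material
8 | 1-[(4S,6S)-4,6-dimethyl-1,3-dioxan-2-yl]propan-2-one | CC(=O)CC1O[C@@H](C)C[C@H](C)O1 | intermediate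
9 | open-chain keto ether boronate (C5–C6 formed, ring B open; auxiliary oxygen shown as the free alcohol) | O=C1CCC[C@](C)(/C=C/CB2OC(C)(C)C(C)(C)O2)[C@H]1[C@@H](O[C@@H](C)C[C@H](C)O)CC(C)=O | intermediate
10 | 8α-hydroxy-6α-{[(2S,4S)-4-hydroxypentan-2-yl]oxy}-8β,10β-dimethyl-9β-vinyl-5α-decalin-4-one | O=C1CCC[C@@]2(C)[C@H]1[C@@H](O[C@@H](C)C[C@H](C)O)C[C@@](C)(O)[C@@H]2C=C | intermediate
11 | 8α-hydroxy-8β,10β-dimethyl-6α-{[(2S)-4-oxopentan-2-yl]oxy}-9β-vinyl-5α-decalin-4-one | O=C1CCC[C@@]2(C)[C@H]1[C@@H](O[C@@H](C)CC(C)=O)C[C@@](C)(O)[C@@H]2C=C | intermediate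
12 | 6α,8α-dihydroxy-8β,10β-dimethyl-9β-vinyl-5α-decalin-4-one | O=C1CCC[C@@]2(C)[C@H]1[C@@H](O)C[C@@](C)(O)[C@@H]2C=C | intermediate
13 | 8β,10β-dimethyl-6α,8α-bis(trimethylsilyloxy)-9β-vinyl-5α-decalin-4-one | O=C1CCC[C@@]2(C)[C@H]1[C@@H](O[Si](C)(C)C)C[C@@](C)(O[Si](C)(C)C)[C@@H]2C=C | intermediate
14 | 8β,10β-dimethyl-6α,8α-bis(trimethylsilyloxy)-9β-vinyl-5α-decal-3-en-4-yl trifluoromethanesulfonate | O=S(=O)(OC1=CCC[C@@]2(C)[C@H]1[C@@H](O[Si](C)(C)C)C[C@@](C)(O[Si](C)(C)C)[C@@H]2C=C)C(F)(F)F | intermediate
15 | 6α,8α-dihydroxy-8β,10β-dimethyl-9β-vinyl-5α-decal-3-en-4-yl trifluoromethanesulfonate | O=S(=O)(OC1=CCC[C@@]2(C)[C@H]1[C@@H](O)C[C@@](C)(O)[C@@H]2C=C)C(F)(F)F | intermediate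
16 | 8α-hydroxy-8β,10β-dimethyl-9β-vinyl-5α-decal-3-ene-4-carboxylic acid 18,6α-lactone | O=C3C1=CCC[C@@]2(C)[C@H]1[C@@H](O3)C[C@@](C)(O)[C@@H]2C=C | intermediate
17 | lithium enolate of the saturated 18,6α-lactone (8-O-lithium alkoxide) | [Li]OC3=C1CCC[C@@]2(C)[C@H]1[C@@H](O3)C[C@@](C)(O[Li])[C@@H]2C=C | intermediate
18 | 8α-hydroxy-4β,8β,10β-trimethyl-9β-vinyl-5α-decalin-4α-carboxylic acid 18,6α-lactone | O=C3[C@]1(C)CCC[C@@]2(C)[C@H]1[C@@H](O3)C[C@@](C)(O)[C@@H]2C=C | intermediate
19 | potassium 6α,8α-dihydroxy-4β,8β,10β-trimethyl-9β-vinyl-5α-decalin-4α-carboxylate | [K+].[O-]C(=O)[C@]1(C)CCC[C@@]2(C)[C@H]1[C@@H](O)C[C@@](C)(O)[C@@H]2C=C | intermediate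
20 | methyl 6α,8α-dihydroxy-4β,8β,10β-trimethyl-9β-vinyl-5α-decalin-4α-carboxylate | COC(=O)[C@]1(C)CCC[C@@]2(C)[C@H]1[C@@H](O)C[C@@](C)(O)[C@@H]2C=C | intermediate
21 | methyl 8α-hydroxy-4β,8β,10β-trimethyl-6α-(triethylsilyloxy)-9β-vinyl-5α-decalin-4α-carboxylate | COC(=O)[C@]1(C)CCC[C@@]2(C)[C@H]1[C@@H](O[Si](CC)(CC)CC)C[C@@](C)(O)[C@@H]2C=C | intermediate
22 | but-2-ynoic acid | CC#CC(=O)O | starting material
23 | (2E)-3-iodobut-2-enoic acid | I/C(C)=C/C(=O)O | intermediate
24 | (2E)-3-iodobut-2-en-1-ol | I/C(C)=C/CO | intermediate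
25 | (2E)-3-iodobut-2-enal | I/C(C)=C/C=O | intermediate
26 | 4-methylfuran-2(5H)-one | CC1=CC(=O)OC1 | starting material
27 | trimethyl[(4-methylfuran-2-yl)oxy]silane | Cc1coc(O[Si](C)(C)C)c1 | intermediate
28 | (5S)-5-[(1S,2E)-1-hydroxy-3-iodobut-2-en-1-yl]-4-methylfuran-2(5H)-one | I/C(C)=C/[C@H](O)[C@H]1OC(=O)C=C1C | intermediate
29 | (5S)-5-[(1S,2E)-3-iodo-1-(triethylsilyloxy)but-2-en-1-yl]-4-methylfuran-2(5H)-one | I/C(C)=C/[C@H](O[Si](CC)(CC)CC)[C@H]1OC(=O)C=C1C | intermediate
30 | B-alkyl-9-BBN from hydroboration of 21 at C12 | COC(=O)[C@]1(C)CCC[C@@]2(C)[C@H]1[C@@H](O[Si](CC)(CC)CC)C[C@@](C)(O)[C@@H]2CCB1C2CCCC1CCC2 | intermediate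
31 | 6,15-bis-O-triethylsilyl ether of the target | COC(=O)[C@]1(C)CCC[C@@]2(C)[C@H]1[C@@H](O[Si](CC)(CC)CC)C[C@@](C)(O)[C@@H]2CC/C(C)=C/[C@H](O[Si](CC)(CC)CC)[C@H]1OC(=O)C=C1C | intermediate
32 | methyl (1R,4aS,5R,6R,8S,8aR)-6,8-dihydroxy-5-[(3E,5S)-5-hydroxy-3-methyl-5-[(2S)-3-methyl-5-oxo-2,5-dihydrofuran-2-yl]pent-3-en-1-yl]-1,4a,6-trimethyldecahydronaphthalene-1-carboxylate | COC(=O)[C@]1(C)CCC[C@@]2(C)[C@H]1[C@@H](O)C[C@@](C)(O)[C@@H]2CC/C(C)=C/[C@H](O)[C@H]1OC(=O)C=C1C | target

**Step count and risks**

Total step count: 18. Longest linear sequence: 11 steps (1, 2, 4, 5, 6, 7, 8, 9, 10, 17, 18).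

Steps most likely to fail:

1. Step 4. What may go wrong: the ionised acetal loses its C7 proton before it is attacked, which erodes the template control at C6. The Lewis acid may also degrade the boronate or open the allyl-transfer transition state, with loss of the C8/C9 control, or closure next to the quaternary C10 may be too slow. Fallback (sets out from 3, returns at 10): cross-metathesis of 3 with allyl chloride (second-generation Hoveyda–Grubbs catalyst) should give the (E)-allylic chloride silyl enol ether F1. TiCl4-mediated opening of acetal 8 by F1 at −78 °C, now a separate operation with no boron present, should give the open-chain keto ether allylic chloride F2. Intramolecular Nozaki–Hiyama–Kishi allylation of the C8 ketone (CrCl2, LiI, THF/DMF), which also runs through a closed chair transition state, would then close ring B to 10.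

2. Step 8. What may go wrong: protonation or O-methylation of the lactone enolate, or methylation from the α face with distortion of ring A (poor facial selectivity at C4). Fallback (sets out from 15, returns at 18): the enol triflate is coupled with Me2CuLi to the C3=C4 methyl alkene diol F3. The 6-hydroxyl is acylated with Se-phenyl carbonochloridoselenoate (PhSeC(O)Cl, pyridine) to the selenocarbonate F4. Bu3SnH/AIBN then generates the alkoxycarbonyl radical on O6, which should cyclise 5-exo onto C4 from the α face, so that C18 and not the methyl group is the entering substituent, giving lactone 18.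

3. Step 5. What may go wrong: retro-aldol opening of ring B or β-elimination across C5–C6 while the β-oxygenated C4 ketone is exposed to base. Fallback (sets out from 10, returns at 15): 10 (its trans-fused isomer, purified) is silylated with N-(trimethylsilyl)imidazole to the bis(trimethylsilyl) ether F5 and converted by KN(SiMe3)2 and Comins' reagent into the silylated enol triflate F6. Methanolic HCl frees the two hydroxyls to give the enol triflate diol F7, which still carries the auxiliary. Only then, with no ketone left in ring A, is the auxiliary removed by Dess–Martin oxidation to the methyl ketone F8 and K2CO3/MeOH elimination, which gives 15. This variant relies on the kinetic C5 selectivity of step 4.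

**Further compounds**

F1 | step 4 | triethyl({(3R)-3-[(1E)-3-chloroprop-1-en-1-yl]-3-methylcyclohex-1-en-1-yl}oxy)silane | C1CCC(O[Si](CC)(CC)CC)=C[C@@]1(C)/C=C/CCl
F2 | step 4 | open-chain keto ether allylic chloride (C5–C6 formed, ring B open) | O=C1CCC[C@](C)(/C=C/CCl)[C@H]1[C@@H](O[C@@H](C)C[C@H](C)O)CC(C)=O
F3 | step 8 | 4,8β,10β-trimethyl-9β-vinyl-5α-decal-3-ene-6α,8α-diol | CC1=CCC[C@@]2(C)[C@H]1[C@@H](O)C[C@@](C)(O)[C@@H]2C=C
F4 | step 8 | O-(8α-hydroxy-4,8β,10β-trimethyl-9β-vinyl-5α-decal-3-en-6α-yl) Se-phenyl selenocarbonate | CC1=CCC[C@@]2(C)[C@H]1[C@@H](OC(=O)[Se]c1ccccc1)C[C@@](C)(O)[C@@H]2C=C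
F5 | step 5 | bis(trimethylsilyl) ether of 10 | O=C1CCC[C@@]2(C)[C@H]1[C@@H](O[C@@H](C)C[C@H](C)O[Si](C)(C)C)C[C@@](C)(O[Si](C)(C)C)[C@@H]2C=C
F6 | step 5 | C3=C4 enol triflate of the bis(trimethylsilyl) ether | O=S(=O)(OC1=CCC[C@@]2(C)[C@H]1[C@@H](O[C@@H](C)C[C@H](C)O[Si](C)(C)C)C[C@@](C)(O[Si](C)(C)C)[C@@H]2C=C)C(F)(F)F
F7 | step 5 | enol triflate diol carrying the hydroxypentyl auxiliary | O=S(=O)(OC1=CCC[C@@]2(C)[C@H]1[C@@H](O[C@@H](C)C[C@H](C)O)C[C@@](C)(O)[C@@H]2C=C)C(F)(F)F
F8 | step 5 | enol triflate carrying the oxopentyl auxiliary | O=S(=O)(OC1=CCC[C@@]2(C)[C@H]1[C@@H](O[C@@H](C)CC(C)=O)C[C@@](C)(O)[C@@H]2C=C)C(F)(F)F
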